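Ring A bears four contiguous substituents (C6 aryloxy, C1 carboxyl, C2 methoxy, C3 carbinol) and just two adjacent CH positions, C4 and C5. The route disconnects ring A at C2–C3 and C4–C5 into a malonate-derived silyl ketene acetal diene, which already holds the C6–O–ring B diaryl ether, the C1 ester and the C2 methoxy oxygen, and the terminal ynone 5-methylhex-1-yn-3-one, which supplies C3, C4 and the side-chain ketone. A single regiocontrolled [4+2] cycloaddition with aromatizing loss of silanol delivers the fully substituted benzoate. The C3 ketone is then reduced under catalyst control to the (R)-carbinol, and three deprotections complete the synthesis.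

Key step: step 12

Remarks on the chemistry (assumptions):
- Ring A locants: C1 carboxyl, C2 OMe, C3 side chain, C4-H, C5-H, C6 O-aryl. The target carbinol is (R) (priorities OH > aryl > CH2 > H).
- ArB = 2-(allyloxy)-6-{[(tert-butyldimethylsilyl)oxy]methyl}-4-methylphenyl.
- Ring B is taken from creosol: its free OH is para to the methyl group and its only open ortho position accepts the formyl group, which fixes the substitution pattern without a regiochemical choice.
- The acetal geometry of diene 11 and the ketal centre of cycloadduct 15 are lost on aromatization and are left undefined; alcohol 13 is racemic and is oxidised.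
- A mixed methyl silyl ketal such as 15 can aromatize by loss of silanol or of methanol; the elimination is therefore run under aprotic base, and the phenol pathway is kept as the fallback.

Step 1
Reactants: 1 2-methoxy-4-methylphenol (creosol)
Product: 2 2-hydroxy-3-methoxy-5-methylbenzaldehyde
Conditions: MgCl2, Et3N, (CH2O)n, MeCN, reflux; 1 M HCl work-up
Reagents that add atoms: paraformaldehyde (as formaldehyde), C=O
Why: Casnati–Skattebøl ortho-formylation, in which the magnesium phenoxide directs formaldehyde to the only free ortho position and a second formaldehyde oxidises the resulting benzylic alkoxide to the aldehyde.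

Step 2
Reactants: 2 2-hydroxy-3-methoxy-5-methylbenzaldehyde
Product: 3 2,3-dihydroxy-5-methylbenzaldehyde
Conditions: BBr3, CH2Cl2, –78 → 0 °C; H2O
Reagents that add atoms: none
Why: Lewis-acid aryl methyl ether cleavage (BBr3 demethylation) of an o-vanillin-type substrate, which the aldehyde tolerates at low temperature.

Step 3
Reactants: 3 2,3-dihydroxy-5-methylbenzaldehyde
Product: 4 3-(allyloxy)-2-hydroxy-5-methylbenzaldehyde
Conditions: NaH (2.2 equiv), DMSO, 20 °C; allyl bromide (1.0 equiv); 1 M HCl quench
Reagents that add atoms: allyl bromide, C=CCBr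
Why: Regioselective Williamson etherification of the dianion, in which the 2-phenoxide is conjugated to and chelated by the formyl group and is the weaker nucleophile, so one equivalent of allyl bromide should alkylate the 3-oxygen.

Step 4
Reactants: 4 3-(allyloxy)-2-hydroxy-5-methylbenzaldehyde
Product: 5 2-(allyloxy)-6-(hydroxymethyl)-4-methylphenol
Conditions: NaBH4, THF/MeOH, 0 °C
Reagents that add atoms: none
Why: Borohydride reduction of an aryl aldehyde, to which the allyl ether and the phenol are inert.

Step 5
Reactants: 5 2-(allyloxy)-6-(hydroxymethyl)-4-methylphenol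
Product: 6 2-(allyloxy)-6-{[(tert-butyldimethylsilyl)oxy]methyl}-4-methylphenol (ArB–OH)
Conditions: TBSCl (1.05 equiv), imidazole, CH2Cl2, 0 °C
Reagents that add atoms: tert-butyldimethylsilyl chloride, CC(C)(C)[Si](C)(C)Cl
Why: Chemoselective silylation, since the primary benzylic hydroxyl of a salicyl alcohol reacts faster than the hydrogen-bonded, doubly ortho-substituted phenol, which stays free as the future diaryl ether oxygen.

Step 6
Reactants: 7 dimethyl malonate
Product: 8 dimethyl 2-acetylmalonate
Conditions: MgCl2, Et3N, AcCl, MeCN, 0 °C → rt; aq. HCl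
Reagents that add atoms: acetyl chloride, CC(=O)Cl
Why: Rathke C-acylation of the magnesium-chelated malonate enolate formed by soft enolization, which avoids O-acylation and double acylation.

Step 7
Reactants: 8 dimethyl 2-acetylmalonate
Product: 9 dimethyl 2-(1-chloroethylidene)malonate
Conditions: POCl3, Bu3N, 100 °C; ice-water; distillation
Reagents that add atoms: phosphoryl chloride, O=P(Cl)(Cl)Cl
Why: Deoxychlorination of the enolised acylmalonate (vinylogous acid chloride formation), a standard entry to 1-chloroalkylidene malonates.

Step 8
Reactants: 6 ArB–OH; 9 dimethyl 2-(1-chloroethylidene)malonate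
Product: 10 dimethyl 2-[1-(ArB-oxy)ethylidene]malonate
Conditions: Cs2CO3, DMF, 0 °C → rt
Reagents that add atoms: none
Why: Nucleophilic vinylic substitution by addition–elimination, in which the caesium phenoxide adds to the β-carbon of the doubly activated chloroalkene and the malonate anion expels chloride; any material that reacts by dehydrochlorination to the allene and re-addition should give the same enol ether.

Step 9
Reactants: 10 dimethyl 2-[1-(ArB-oxy)ethylidene]malonate
Product: 11 methyl 3-(ArB-oxy)-2-[methoxy(trimethylsilyloxy)methylidene]but-3-enoate (3-aryloxy-1-methoxy-2-methoxycarbonyl-1-trimethylsilyloxybuta-1,3-diene)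
Conditions: LiN(iPr)2 (1.1 equiv), THF, –78 °C; Me3SiCl, –78 → 0 °C; pentane, filtration under Ar; used crude
Reagents that add atoms: chlorotrimethylsilane, C[Si](C)(C)Cl
Why: Vinylogous (γ) enolization of the alkylidene malonate and O-silylation of the extended enolate, as used for vinylketene acetals from β-alkoxycrotonates; the two ester groups are equivalent, so only one constitution can form.

Step 10
Reactants: 12 isovaleraldehyde (3-methylbutanal)
Product: 13 5-methylhex-1-yn-3-ol (racemic)
Conditions: HC≡CMgBr, THF, 0 °C; aq. NH4Cl
Reagents that add atoms: ethynylmagnesium bromide, C#C[Mg]Br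
Why: Grignard addition of an acetylide to an aliphatic aldehyde; the new carbinol centre is racemic and is removed by the next oxidation.

Step 11
Reactants: 13 5-methylhex-1-yn-3-ol
Product: 14 5-methylhex-1-yn-3-one
Conditions: Dess–Martin periodinane, NaHCO3, CH2Cl2, 0 °C → rt; careful concentration
Reagents that add atoms: none
Why: Dess–Martin oxidation of a propargylic alcohol under buffered neutral conditions, which spares the base- and nucleophile-sensitive terminal ynone.

Step 12
Reactants: 11 methyl 3-(ArB-oxy)-2-[methoxy(trimethylsilyloxy)methylidene]but-3-enoate; 14 5-methylhex-1-yn-3-one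
Product: 16 methyl 6-(ArB-oxy)-2-methoxy-3-(3-methylbutanoyl)benzoate, via cyclohexa-1,4-diene methyl silyl ketal cycloadduct 15 (not isolated)
Conditions: 14 (2 equiv), PhMe, 90 °C, sealed tube; evaporate; DBU (1.2 equiv), CH2Cl2, 0 °C → rt
Reagents that add atoms: none
Why: The ketene acetal and the 3-aryloxy group both make the CH2 terminus of the diene its nucleophilic end, so it should bond to the electrophilic terminal carbon of the ynone (C4–C5) while the acetal carbon bonds to the acyl-bearing alkyne carbon (C2–C3), either through a concerted asynchronous [4+2] transition state or through vinylogous Mukaiyama–Michael addition and ring closure, both leading to cyclohexa-1,4-diene 15. The closest known reaction type is the Diels–Alder/aromatization of 1,1-dioxygenated vinylketene acetals with acetylenic ketones and esters to give anisoles and salicylates. Ring A is closed as a six-membered carbocycle by this intermolecular [4+2] cycloaddition, and no stereocentre survives because the ketal carbon of 15 becomes aromatic C2. Two selectivities are needed: the regiochemistry, secured by the matched donor pattern of the diene and the single acceptor terminus of the ynone, and the mode of aromatization, secured by carrying out the elimination with an aprotic amidine base, where the ester- and ketone-stabilised anion formed by removal of a C5 proton should expel the better leaving group, trimethylsilanolate, and keep the C2 methoxy group. The 2-ester and 3-aryloxy substituents favour the s-cis conformer of the diene, and excess ynone compensates for its volatility.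

Step 13
Reactants: 16 methyl 6-(ArB-oxy)-2-methoxy-3-(3-methylbutanoyl)benzoate
Product: 17 methyl 6-(ArB-oxy)-3-[(1R)-1-hydroxy-3-methylbutyl]-2-methoxybenzoate
Conditions: RuCl(p-cymene)[(R,R)-TsDPEN] (2 mol %), HCO2H/Et3N (5:2), DMF, 35 °C
Reagents that add atoms: none
Why: Noyori–Ikariya asymmetric transfer hydrogenation, in which outer-sphere hydride and proton transfer with an arene CH/π contact to the aryl group lets the (R,R)-ligand set the (R)-carbinol, the same sense as (R)-1-phenylethanol from acetophenone since the priority order OH > aryl > alkyl is unchanged.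

Step 14
Reactants: 17 methyl 6-(ArB-oxy)-3-[(1R)-1-hydroxy-3-methylbutyl]-2-methoxybenzoate
Product: 18 methyl 6-(2-{[(tert-butyldimethylsilyl)oxy]methyl}-6-hydroxy-4-methylphenoxy)-3-[(1R)-1-hydroxy-3-methylbutyl]-2-methoxybenzoate
Conditions: Pd(PPh3)4 (5 mol %), morpholine (5 equiv), THF, rt
Reagents that add atoms: none
Why: Tsuji–Trost deallylation, in which zerovalent palladium ionises the aryl allyl ether to a π-allyl complex that morpholine traps irreversibly, under neutral conditions that leave the carbinol stereocentre untouched.

Step 15
Reactants: 18 methyl 6-(2-{[(tert-butyldimethylsilyl)oxy]methyl}-6-hydroxy-4-methylphenoxy)-3-[(1R)-1-hydroxy-3-methylbutyl]-2-methoxybenzoate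
Product: 19 methyl 6-[2-hydroxy-6-(hydroxymethyl)-4-methylphenoxy]-3-[(1R)-1-hydroxy-3-methylbutyl]-2-methoxybenzoate
Conditions: Bu4NF (3 equiv), THF, 0 °C → rt; pH 7 buffer
Reagents that add atoms: none
Why: Fluoride-mediated desilylation driven by Si–F bond formation, chosen over acid because the benzylic carbinol, ortho to methoxy and para to aryloxy, would ionise under acidic conditions.

Step 16
Reactants: 19 methyl 6-[2-hydroxy-6-(hydroxymethyl)-4-methylphenoxy]-3-[(1R)-1-hydroxy-3-methylbutyl]-2-methoxybenzoate
Product: 20 6-[2-hydroxy-6-(hydroxymethyl)-4-methylphenoxy]-3-[(1R)-1-hydroxy-3-methylbutyl]-2-methoxybenzoic acid (target)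
Conditions: NaSEt (6 equiv), DMF, 60 °C, Ar; then 1 M HCl to pH 4, 0 °C
Reagents that add atoms: none
Why: SN2 dealkylation of the methyl ester by thiolate at the O–CH3 carbon (alkyl–oxygen cleavage), which is indifferent to the two ortho substituents that block the carbonyl, while the aryl methyl ether needs much higher temperature and the stereocentre is not involved.

Compound list
1 | 2-methoxy-4-methylphenol (creosol) | COc1cc(C)ccc1O | starting material
2 | 2-hydroxy-3-methoxy-5-methylbenzaldehyde | COc1cc(C)cc(C=O)c1O | intermediate
3 | 2,3-dihydroxy-5-methylbenzaldehyde | Cc1cc(O)c(O)c(C=O)c1 | intermediate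
4 | 3-(allyloxy)-2-hydroxy-5-methylbenzaldehyde | C=CCOc1cc(C)cc(C=O)c1O | intermediate
5 | 2-(allyloxy)-6-(hydroxymethyl)-4-methylphenol | C=CCOc1cc(C)cc(CO)c1O | intermediate
6 | 2-(allyloxy)-6-{[(tert-butyldimethylsilyl)oxy]methyl}-4-methylphenol | C=CCOc1cc(C)cc(CO[Si](C)(C)C(C)(C)C)c1O | intermediate
7 | dimethyl malonate | COC(=O)CC(=O)OC | starting material
8 | dimethyl 2-acetylmalonate | COC(=O)C(C(C)=O)C(=O)OC | intermediate
9 | dimethyl 2-(1-chloroethylidene)malonate | COC(=O)C(=C(C)Cl)C(=O)OC | intermediate
10 | dimethyl 2-{1-[2-(allyloxy)-6-{[(tert-butyldimethylsilyl)oxy]methyl}-4-methylphenoxy]ethylidene}malonate | COC(=O)C(=C(C)Oc1c(OCC=C)cc(C)cc1CO[Si](C)(C)C(C)(C)C)C(=O)OC | intermediate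
11 | methyl 3-[2-(allyloxy)-6-{[(tert-butyldimethylsilyl)oxy]methyl}-4-methylphenoxy]-2-[methoxy(trimethylsilyloxy)methylidene]but-3-enoate (acetal geometry undefined) | C=C(Oc1c(OCC=C)cc(C)cc1CO[Si](C)(C)C(C)(C)C)C(C(=O)OC)=C(OC)O[Si](C)(C)C | intermediate
12 | isovaleraldehyde (3-methylbutanal) | CC(C)CC=O | starting material
13 | 5-methylhex-1-yn-3-ol (racemic) | C#CC(O)CC(C)C | intermediate
14 | 5-methylhex-1-yn-3-one | C#CC(=O)CC(C)C | intermediate
15 | methyl 2-(ArB-oxy)-6-methoxy-5-(3-methylbutanoyl)-6-(trimethylsilyloxy)cyclohexa-1,4-diene-1-carboxylate (racemic ketal carbon, not isolated) | COC(=O)C1=C(Oc2c(OCC=C)cc(C)cc2CO[Si](C)(C)C(C)(C)C)CC=C(C(=O)CC(C)C)C1(OC)O[Si](C)(C)C | intermediate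
16 | methyl 6-[2-(allyloxy)-6-{[(tert-butyldimethylsilyl)oxy]methyl}-4-methylphenoxy]-2-methoxy-3-(3-methylbutanoyl)benzoate | COc1c(C(=O)CC(C)C)ccc(Oc2c(OCC=C)cc(C)cc2CO[Si](C)(C)C(C)(C)C)c1C(=O)OC | intermediate
17 | methyl 6-[2-(allyloxy)-6-{[(tert-butyldimethylsilyl)oxy]methyl}-4-methylphenoxy]-3-[(1R)-1-hydroxy-3-methylbutyl]-2-methoxybenzoate | COc1c([C@H](O)CC(C)C)ccc(Oc2c(OCC=C)cc(C)cc2CO[Si](C)(C)C(C)(C)C)c1C(=O)OC | intermediate
18 | methyl 6-(2-{[(tert-butyldimethylsilyl)oxy]methyl}-6-hydroxy-4-methylphenoxy)-3-[(1R)-1-hydroxy-3-methylbutyl]-2-methoxybenzoate | COc1c([C@H](O)CC(C)C)ccc(Oc2c(O)cc(C)cc2CO[Si](C)(C)C(C)(C)C)c1C(=O)OC | intermediate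
19 | methyl 6-[2-hydroxy-6-(hydroxymethyl)-4-methylphenoxy]-3-[(1R)-1-hydroxy-3-methylbutyl]-2-methoxybenzoate | COc1c([C@H](O)CC(C)C)ccc(Oc2c(O)cc(C)cc2CO)c1C(=O)OC | intermediate
20 | 6-[2-hydroxy-6-(hydroxymethyl)-4-methylphenoxy]-3-[(1R)-1-hydroxy-3-methylbutyl]-2-methoxybenzoic acid | COc1c([C@H](O)CC(C)C)ccc(Oc2c(O)cc(C)cc2CO)c1C(=O)O | target

Total step count: 16. Longest linear sequence: 12 steps (steps 1–5, 8, 9, 12–16, from creosol).

Steps most likely to fail:

1. Step 12. The cycloadduct may aromatize by expelling methanol instead of silanol, or the ketene acetal may be partly hydrolysed before it reacts, so that the C2 oxygen ends up as a free phenol. The fallback sets out from 11 and 14. The cycloaddition is run as before to 15, and the crude adduct is stirred with K2CO3 in MeOH at 0 °C. This removes the silyl group from the ketal, expels methoxide and lets the dienone tautomerise to methyl 6-(ArB-oxy)-2-hydroxy-3-(3-methylbutanoyl)benzoate F1; any 16 already present is unaffected. O-Methylation of F1 with MeI and K2CO3 in DMF at 40 °C returns to the route at 16.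

2. Step 8. Addition of the doubly ortho-substituted phenoxide to the tetrasubstituted chloroalkene may be slow, letting base-induced consumption of the electrophile compete. The fallback sets out from 9. Dehydrochlorination with Et3N in Et2O at 0 °C should give dimethyl 2-vinylidenemalonate F2, used at once. DABCO-catalysed conjugate addition of phenol 6 to the unhindered central allene carbon of F2 in MeCN, with base equilibration into conjugation, returns to the route at 10.

3. Step 13. Facial discrimination or turnover may be poor because the carbonyl sits next to an ortho-methoxy group on an electron-rich ring. The fallback sets out from 16. Corey–Bakshi–Shibata reduction with (S)-2-methyl-CBS-oxazaborolidine and catecholborane in toluene at –78 °C should give the same (R)-alcohol, with the aryl group as the large substituent, and returns to the route at 17. Catecholborane is used in place of BH3 so that the allyl ether is not hydroborated. It makes no compound outside the list (F0).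

Further compounds
F1 | step 12 | methyl 6-[2-(allyloxy)-6-{[(tert-butyldimethylsilyl)oxy]methyl}-4-methylphenoxy]-2-hydroxy-3-(3-methylbutanoyl)benzoate | COC(=O)c1c(O)c(C(=O)CC(C)C)ccc1Oc1c(OCC=C)cc(C)cc1CO[Si](C)(C)C(C)(C)C
F2 | step 8 | dimethyl 2-vinylidenemalonate | C=C=C(C(=O)OC)C(=O)OC
F0 | step 13 | none | none
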